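The trans-decalin is disconnected at C4–C5 and C9–C10 (labdane numbering) back to an acyclic (3E,7E)-dienyl acetate carrying a 2,2-disubstituted oxirane. Cp2TiCl opens the oxirane to the tertiary C-4 radical, which closes ring A onto C-5 and then ring B onto C-9. One operation sets C-4, C-5, C-9 and C-10, turns the oxirane oxygen into the C-18 hydroxyl and leaves a C8=C17 alkene for hydration. The step exploits the hydroxymethyl-bearing quaternary C-4 (oxirane C4–C18 as masked radical) and the equatorial C-6 acetoxy group on ring B, the precursor's only stereocentre, which steers the fold. The diene side chain is attached last by Negishi coupling.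

Key step: step 10

Remark: atom numbers C-1 to C-20 are those of the labdane skeleton of the target (C-18 = CH2OH on C-4, C-17 = methyl on C-8, C-20 = methyl on C-10, C-11 to C-16 = side chain).
Remark: the oxirane carbon of 7 and 13–16 is carried as a 1:1 mixture of epimers, which is harmless because step 10 converts it into a planar radical.

Step 1
Reactants: 1 5-bromo-2-methylpent-1-ene; 2 ethyl but-2-ynoate
Product: 6 ethyl (2E)-3,7-dimethylocta-2,7-dienoate, via (4-methylpent-4-en-1-yl)magnesium bromide 3 (not isolated), via (4-methylpent-4-en-1-yl)copper 4 (not isolated), via alkenylcopper syn-adduct 5 (not isolated)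
Conditions: Mg, THF; CuI (1.0 equiv), THF, −78 °C; then 2, −78 °C; 1 M HCl quench at −78 °C
Reagents that add atoms: none
Why: Syn-carbocupration of the ynoate by the organocopper 4 at −78 °C and protonation of the alkenylcopper 5 with retention (a known route to (E)-3-methylalk-2-enoates) should place the new chain trans to the ester; no stereocentre is formed.

Step 2
Reactants: 6 ethyl (2E)-3,7-dimethylocta-2,7-dienoate
Product: 7 ethyl (2E)-3-methyl-6-(2-methyloxiran-2-yl)hex-2-enoate
Conditions: 3-chloroperoxybenzoic acid, NaHCO3, CH2Cl2, 0 °C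
Reagents that add atoms: 3-chloroperoxybenzoic acid, OOC(=O)c1cccc(Cl)c1
Why: Prilezhaev epoxidation is chemoselective for the electron-rich 1,1-disubstituted alkene over the conjugated enoate, and the racemic oxirane carbon needs no control because step 10 converts it into a planar radical.

Step 3
Reactants: 8 5-chloro-2-methylpent-2-ene
Product: 9 (2E)-5-chloro-2-methylpent-2-en-1-ol
Conditions: SeO2 (cat.), tert-butyl hydroperoxide, salicylic acid (cat.), CH2Cl2, 0 °C to rt
Reagents that add atoms: tert-butyl hydroperoxide, CC(C)(C)OO (oxygen relayed by the catalyst selenium dioxide, O=[Se]=O)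
Why: Riley allylic oxidation (ene reaction with SeO2 then [2,3]-sigmatropic shift, tert-butyl hydroperoxide as terminal oxidant) hydroxylates the (E)-methyl group of the trisubstituted alkene selectively, fixing the (E)-geometry needed later for an equatorial C-11.

Step 4
Reactants: 9 (2E)-5-chloro-2-methylpent-2-en-1-ol
Product: 10 (2E)-1-bromo-5-chloro-2-methylpent-2-ene
Conditions: CBr4, PPh3, CH2Cl2, 0 °C
Reagents that add atoms: tetrabromomethane, BrC(Br)(Br)Br
Why: The Appel reaction converts the primary allylic alcohol into the bromide under neutral conditions with retention of the (E)-alkene and without touching the alkyl chloride.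

Step 5
Reactants: 10 (2E)-1-bromo-5-chloro-2-methylpent-2-ene
Product: 11 {[(2E)-5-chloro-2-methylpent-2-en-1-yl]sulfonyl}benzene
Conditions: sodium benzenesulfinate (1.0 equiv), DMF, 0 °C to rt
Reagents that add atoms: sodium benzenesulfinate, [Na+].[O-]S(=O)c1ccccc1
Why: SN2 substitution by the S-nucleophilic sulfinate is much faster at the allylic bromide than at the primary alkyl chloride, giving the allylic sulfone without allylic transposition.

Step 6
Reactants: 11 {[(2E)-5-chloro-2-methylpent-2-en-1-yl]sulfonyl}benzene; 7 ethyl (2E)-3-methyl-6-(2-methyloxiran-2-yl)hex-2-enoate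
Product: 13 (3E,7E)-1-chloro-4,8-dimethyl-11-(2-methyloxiran-2-yl)-5-(phenylsulfonyl)undeca-3,7-dien-6-one, via lithiated sulfone 12 (not isolated)
Conditions: 11 (2.1 equiv), lithium diisopropylamide (2.1 equiv), THF, −78 °C; then 7 (1.0 equiv), −78 to −40 °C; aq. NH4Cl
Reagents that add atoms: none
Why: Claisen-type C-acylation of the α-sulfonyl allyl carbanion by the ester forms the C6–C7 bond through the α-carbon (the second equivalent of carbanion deprotonates the acidic β-keto sulfone), the (E)-alkenes are retained, the primary chloride is not displaced at −78 °C, and the new sulfone-bearing centre is removed in step 7.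

Step 7
Reactants: 13 (3E,7E)-1-chloro-4,8-dimethyl-11-(2-methyloxiran-2-yl)-5-(phenylsulfonyl)undeca-3,7-dien-6-one
Product: 14 (3E,7E)-1-chloro-4,8-dimethyl-11-(2-methyloxiran-2-yl)undeca-3,7-dien-6-one
Conditions: SmI2 (2.5 equiv), THF/MeOH, −78 °C
Reagents that add atoms: none
Why: Reductive desulfonylation of the β-keto sulfone by SmI2 (electron transfer, loss of sulfinate, kinetic α-protonation of the samarium dienolate by methanol) is faster than reduction of the enone, oxirane or alkyl chloride and leaves the C8=C9 alkene out of conjugation.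

Step 8
Reactants: 14 (3E,7E)-1-chloro-4,8-dimethyl-11-(2-methyloxiran-2-yl)undeca-3,7-dien-6-one
Product: 15 (3E,6R,7E)-1-chloro-4,8-dimethyl-11-(2-methyloxiran-2-yl)undeca-3,7-dien-6-ol
Conditions: (S)-2-methyl-CBS-oxazaborolidine (0.3 equiv), catecholborane (1.8 equiv), toluene, −78 °C
Reagents that add atoms: none
Why: Corey–Bakshi–Shibata reduction, in which the alkenyl group acts as the large and the allylic CH2 group as the small substituent, should deliver hydride from the (S)-catalyst–borane complex to give the (6R)-allylic alcohol, the only stereocentre the precursor needs.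

Step 9
Reactants: 15 (3E,6R,7E)-1-chloro-4,8-dimethyl-11-(2-methyloxiran-2-yl)undeca-3,7-dien-6-ol
Product: 16 (3E,6R,7E)-1-chloro-4,8-dimethyl-11-(2-methyloxiran-2-yl)undeca-3,7-dien-6-yl acetate
Conditions: Ac2O, Et3N, DMAP (cat.), CH2Cl2, 0 °C
Reagents that add atoms: acetic anhydride, CC(=O)OC(C)=O
Why: DMAP-catalysed acylation of the secondary allylic alcohol installs the acetate of the target with retention at C-6 and makes the C-6 oxygen substituent small for the facial control needed in step 10.

Step 10
Reactants: 16 (3E,6R,7E)-1-chloro-4,8-dimethyl-11-(2-methyloxiran-2-yl)undeca-3,7-dien-6-yl acetate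
Product: 17 (4S,5S,6R,9R,10S)-6-acetoxy-12-chloro-13,14,15,16-tetranorlabd-8(17)-en-18-ol
Conditions: Cp2TiCl2 (2.5 equiv), Mn dust (8 equiv), degassed THF, rt, slow addition of 16 at high dilution; aq. NaH2PO4 work-up
Reagents that add atoms: none
Why: Cp2TiCl (trivalent titanium, formed from Cp2TiCl2 and Mn) opens the oxirane by single-electron transfer at the more substituted C–O bond, giving the tertiary C-4 radical with the oxygen kept on C-18 as a titanium alkoxide; this radical adds 6-endo-trig to C-5 of the C5=C10 alkene (ring A, C4–C5 bond), the new tertiary C-10 radical adds 6-endo-trig to C-9 (ring B), and the C-8 radical is captured by a second Cp2TiCl and loses β-hydride to give the C8=C17 alkene. The closest known reaction type is the titanocene-mediated radical cyclization of epoxypolyprenes to trans-decalins bearing an exocyclic alkene. Both rings close in the 6-endo mode through chair-like transition states because each radical attacks the less substituted carbon of a trisubstituted alkene and leaves a tertiary radical. C-4: both oxirane epimers give the same planar radical and the bulky CH2O–[Ti] group takes the equatorial site, trans to C-20, to avoid the syn-axial C-20 methyl; C-5: allylic 1,3-strain with the C-20 methyl holds H-6 in the alkene plane and the radical adds anti to the C-7 chain, which puts the acetate equatorial and relays the (6R) centre; C-10 and C-9: the two (E)-alkenes folded chair–chair give the trans ring fusion and an equatorial C-11. The step needs cyclization to outrun trapping of the C-4 radical (slow addition, high dilution) and facial selectivity at C-5, which rests on the small acetoxy group versus the branched C-7 chain.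

Step 11
Reactants: 17 (4S,5S,6R,9R,10S)-6-acetoxy-12-chloro-13,14,15,16-tetranorlabd-8(17)-en-18-ol
Product: 18 (4S,5S,6R,8S,9S,10R)-6-acetoxy-12-chloro-13,14,15,16-tetranorlabdane-8,18-diol
Conditions: Co(acac)2 (20 mol%), PhSiH3, O2 (1 atm), THF, rt; then Me2S
Reagents that add atoms: dioxygen, O=O
Why: Mukaiyama hydration (cobalt hydride hydrogen-atom transfer to the terminal CH2, capture of the tertiary C-8 radical by O2, reduction of the peroxide) gives the Markovnikov alcohol, O2 approaching equatorially on the face opposite the syn-axial C-20 methyl so that the hydroxyl is equatorial and C-17 axial, and any Δ7 isomer from step 10 converges on the same radical.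

Step 12
Reactants: 18 (4S,5S,6R,8S,9S,10R)-6-acetoxy-12-chloro-13,14,15,16-tetranorlabdane-8,18-diol; 19 2-chlorobuta-1,3-diene (chloroprene)
Product: 22 (4S,5S,6R,8S,9S,10R)-6-acetoxylabda-13(16),14-diene-8,18-diol, via buta-1,3-dien-2-ylmagnesium chloride 20 (not isolated), via buta-1,3-dien-2-ylzinc chloride 21 (not isolated)
Conditions: 19, Mg, THF, reflux; ZnCl2, 0 °C; then 18, 21 (4 equiv), Pd2(dba)3 (2 mol%), tricyclopentylphosphine (8 mol%), N-methylimidazole, THF/NMP, 80 °C
Reagents that add atoms: none
Why: Negishi sp3–sp2 cross-coupling: the electron-rich trialkylphosphine–palladium catalyst undergoes oxidative addition to the primary alkyl chloride, transmetalation with the dienylzinc 21 and reductive elimination faster than β-hydride elimination, and the organozinc leaves the acetate untouched while an excess compensates for the two hydroxyl groups.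

Compound list
1 | 5-bromo-2-methylpent-1-ene | C=C(C)CCCBr | starting material
2 | ethyl but-2-ynoate | CC#CC(=O)OCC | starting material
3 | (4-methylpent-4-en-1-yl)magnesium bromide | C=C(C)CCC[Mg]Br | intermediate
4 | (4-methylpent-4-en-1-yl)copper | C=C(C)CCC[Cu] | intermediate
5 | ethyl (2Z)-2-cuprio-3,7-dimethylocta-2,7-dienoate (alkenylcopper syn-adduct, copper cis to the new chain) | CCOC(=O)/C([Cu])=C(\C)CCCC(C)=C | intermediate
6 | ethyl (2E)-3,7-dimethylocta-2,7-dienoate | CCOC(=O)/C=C(\C)CCCC(C)=C | intermediate
7 | ethyl (2E)-3-methyl-6-(2-methyloxiran-2-yl)hex-2-enoate (racemic at the oxirane carbon) | CCOC(=O)/C=C(\C)CCCC1(C)CO1 | intermediate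
8 | 5-chloro-2-methylpent-2-ene | CC(C)=CCCCl | starting material
9 | (2E)-5-chloro-2-methylpent-2-en-1-ol | OC/C(C)=C/CCCl | intermediate
10 | (2E)-1-bromo-5-chloro-2-methylpent-2-ene | BrC/C(C)=C/CCCl | intermediate
11 | {[(2E)-5-chloro-2-methylpent-2-en-1-yl]sulfonyl}benzene | O=S(=O)(C/C(C)=C/CCCl)c1ccccc1 | intermediate
12 | {[(2E)-5-chloro-1-lithio-2-methylpent-2-en-1-yl]sulfonyl}benzene (lithiated sulfone) | [Li]C(/C(C)=C/CCCl)S(=O)(=O)c1ccccc1 | intermediate
13 | (3E,7E)-1-chloro-4,8-dimethyl-11-(2-methyloxiran-2-yl)-5-(phenylsulfonyl)undeca-3,7-dien-6-one (mixture of diastereomers at C-5 of the chain and at the oxirane carbon) | O=C(/C=C(\C)CCCC1(C)CO1)C(/C(C)=C/CCCl)S(=O)(=O)c1ccccc1 | intermediate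
14 | (3E,7E)-1-chloro-4,8-dimethyl-11-(2-methyloxiran-2-yl)undeca-3,7-dien-6-one (both oxirane epimers) | O=C(/C=C(\C)CCCC1(C)CO1)C/C(C)=C/CCCl | intermediate
15 | (3E,6R,7E)-1-chloro-4,8-dimethyl-11-(2-methyloxiran-2-yl)undeca-3,7-dien-6-ol (both oxirane epimers) | O[C@H](C/C(C)=C/CCCl)/C=C(\C)CCCC1(C)CO1 | intermediate
16 | (3E,6R,7E)-1-chloro-4,8-dimethyl-11-(2-methyloxiran-2-yl)undeca-3,7-dien-6-yl acetate (both oxirane epimers) | CC(=O)O[C@H](C/C(C)=C/CCCl)/C=C(\C)CCCC1(C)CO1 | intermediate
17 | (4S,5S,6R,9R,10S)-6-acetoxy-12-chloro-13,14,15,16-tetranorlabd-8(17)-en-18-ol (trans-decalin; equatorial 6-acetoxy; equatorial CH2OH on C-4 trans to the C-10 methyl; 2-chloroethyl on C-9 cis to the C-10 methyl; exocyclic C8=CH2) | ClCC[C@H]1[C@]2(C)CCC[C@](C)(CO)[C@H]2[C@H](OC(C)=O)CC1=C | intermediate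
18 | (4S,5S,6R,8S,9S,10R)-6-acetoxy-12-chloro-13,14,15,16-tetranorlabdane-8,18-diol (as 17, with equatorial 8-hydroxyl and axial C-17 methyl) | ClCC[C@H]1[C@]2(C)CCC[C@](C)(CO)[C@H]2[C@H](OC(C)=O)C[C@]1(C)O | intermediate
19 | 2-chlorobuta-1,3-diene (chloroprene) | C=CC(Cl)=C | starting material
20 | buta-1,3-dien-2-ylmagnesium chloride | C=CC(=C)[Mg]Cl | intermediate
21 | buta-1,3-dien-2-ylzinc chloride | C=CC(=C)[Zn]Cl | intermediate
22 | (4S,5S,6R,8S,9S,10R)-6-acetoxylabda-13(16),14-diene-8,18-diol (ent-labdane series) | C=CC(=C)CC[C@H]1[C@]2(C)CCC[C@](C)(CO)[C@H]2[C@H](OC(C)=O)C[C@]1(C)O | target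

Total step count: 12. Longest linear sequence: 10 steps (from 8 to 22, steps 3 to 12); steps 1 and 2 form the second branch, which joins in step 6.

Steps most likely to fail, with one fallback each:

First, step 10. The first radical addition may show poor facial selectivity at C-5 with respect to the C-6 stereocentre, and the hindered C-4 radical may be trapped by Cp2TiCl before it cyclizes. The fallback moves the control element from the acetate to a free hydroxyl, the smallest possible C-6 substituent, and introduces the acetate only after ring formation. It sets out from 15, which is submitted to the same Cp2TiCl2/Mn conditions to give (4S,5S,6R,9R,10S)-12-chloro-13,14,15,16-tetranorlabd-8(17)-ene-6,18-diol F1. Exhaustive acetylation (Ac2O, DMAP, pyridine) should give (4S,5S,6R,9R,10S)-12-chloro-13,14,15,16-tetranorlabd-8(17)-ene-6,18-diyl diacetate F2. Regioselective methanolysis of the unhindered primary C-18 acetate (K2CO3, MeOH, −20 °C), the hindered equatorial C-6 acetate reacting far more slowly, returns the route at 17.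

Second, step 11. Dioxygen capture of the C-8 radical may occur from the wrong face, or the radical may be reduced to the alkane. The fallback replaces the radical hydration by a polar one. It sets out from 17: oxymercuration (Hg(OAc)2, THF/H2O), with water attacking C-8 on the face opposite the C-20 methyl, should give [(4S,5S,6R,8S,9S,10R)-6-acetoxy-12-chloro-8,18-dihydroxy-13,14,15,16-tetranorlabdan-17-yl]mercury acetate F3. Brief demercuration with NaBH4 (aq. NaOH, 0 °C) rejoins the route at 18.

Third, step 12. The dienylzinc reagent may be protonated by the two hydroxyl groups, the alkylpalladium intermediate may undergo β-hydride elimination, and the 2-substituted butadiene may oligomerise at 80 °C. The fallback builds the diene by metathesis instead of cross-coupling with a dienyl metal. It sets out from 18 and runs as follows: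
- Halide exchange (NaI, butanone, reflux) gives (4S,5S,6R,8S,9S,10R)-6-acetoxy-12-iodo-13,14,15,16-tetranorlabdane-8,18-diol F4.
- Alkyl Sonogashira coupling with ethynyltrimethylsilane ([(π-allyl)PdCl]2, 1,3-bis(1-adamantyl)imidazolium chloride, CuI, Cs2CO3, DMF/Et2O, 45 °C) gives (4S,5S,6R,8S,9S,10R)-6-acetoxy-14-(trimethylsilyl)-15,16-dinorlabd-13-yne-8,18-diol F5.
- Buffered desilylation (tetrabutylammonium fluoride, AcOH, THF, 0 °C) gives (4S,5S,6R,8S,9S,10R)-6-acetoxy-15,16-dinorlabd-13-yne-8,18-diol F6.
- Enyne cross-metathesis with ethylene (second-generation Grubbs catalyst, ethylene 1 atm, CH2Cl2, 40 °C) converts the terminal alkyne into the 2-substituted buta-1,3-diene and arrives at 22.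

Further compounds
F1 | step 10 | (4S,5S,6R,9R,10S)-12-chloro-13,14,15,16-tetranorlabd-8(17)-ene-6,18-diol | ClCC[C@H]1[C@]2(C)CCC[C@](C)(CO)[C@H]2[C@H](O)CC1=C
F2 | step 10 | (4S,5S,6R,9R,10S)-12-chloro-13,14,15,16-tetranorlabd-8(17)-ene-6,18-diyl diacetate | ClCC[C@H]1[C@]2(C)CCC[C@](C)(COC(C)=O)[C@H]2[C@H](OC(C)=O)CC1=C
F3 | step 11 | [(4S,5S,6R,8S,9S,10R)-6-acetoxy-12-chloro-8,18-dihydroxy-13,14,15,16-tetranorlabdan-17-yl]mercury acetate | ClCC[C@H]1[C@]2(C)CCC[C@](C)(CO)[C@H]2[C@H](OC(C)=O)C[C@]1(C[Hg]OC(C)=O)O
F4 | step 12 | (4S,5S,6R,8S,9S,10R)-6-acetoxy-12-iodo-13,14,15,16-tetranorlabdane-8,18-diol | ICC[C@H]1[C@]2(C)CCC[C@](C)(CO)[C@H]2[C@H](OC(C)=O)C[C@]1(C)O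
F5 | step 12 | (4S,5S,6R,8S,9S,10R)-6-acetoxy-14-(trimethylsilyl)-15,16-dinorlabd-13-yne-8,18-diol | C[Si](C)(C)C#CCC[C@H]1[C@]2(C)CCC[C@](C)(CO)[C@H]2[C@H](OC(C)=O)C[C@]1(C)O
F6 | step 12 | (4S,5S,6R,8S,9S,10R)-6-acetoxy-15,16-dinorlabd-13-yne-8,18-diol | C#CCC[C@H]1[C@]2(C)CCC[C@](C)(CO)[C@H]2[C@H](OC(C)=O)C[C@]1(C)O
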